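## Analysis of the target

Compound 21 has one carbocycle, a cyclopent-2-en-1-one (C1 carbonyl, C2=C3, C4, C5). C4 carries an acetoxy group, the fully substituted C5 carries a hydroxyl and a pentadecyl chain, and the first chain carbon, C1', is a secondary carbinol. This atom numbering is used for every intermediate below.

The three stereocentres are contiguous and all oxygen-bearing: C4 (R), C5 (S) and C1' (S). On the ring the C4 acetate is trans to the C5 hydroxyl and cis to the side chain. The C4 and C1' oxygens are syn across C5, so with C5 as a carbonyl the C4–C5–C1' array is pseudo-meso.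

The sensitive groups are:
- the γ-acyloxy enone (base, zerovalent palladium);
- the tertiary α-ketol (acyloin shift);
- the C1–C5–C4 β-hydroxy ketone relation, which allows retro-aldol cleavage once O4 is free;
- the acetate, which can migrate to O1'.

The synthesis is hard for two reasons. C5 is a quaternary carbinol between two oxygenated stereocentres, and only one of three hydroxyls may be acylated.

The strategy rests on the C1–C5 bond. C5 is a tertiary carbinol bonded directly to the ring ketone C1, an α-ketol, which is the retron of an intramolecular aldehyde–ketone benzoin reaction.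

## Retrosynthetic reasoning

**21 back to 20 and 19 (protecting-group logic).** The two hydroxyls that must stay free, O5 and O1', form a 1,2-diol and can share one isopropylidene acetal. O4 is trans to O5 on the ring and cannot join a five-membered acetal with it. Removing the acetal from 20 is therefore the last step, and 20 comes from acylation of the only free hydroxyl of 19.

**19 back to 18 (acetal migration).** The same isopropylidene group can sit on O4 and O1' as a six-membered acetal fused to the cyclopentenone. That isomer is the strained one: a dioxane with an axial methyl, fused to a nearly flat ring. Acid should therefore move the acetal to O5/O1' and release O4. One acetal thus serves twice, and O4 and O1' need no separate protecting groups.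

**18 back to 16 (C2=C3).** The double bond is removed next. In the saturated ketol 16 only C2 is enolizable, so a silyl enol ether / palladium dehydrogenation can only place the alkene at C2=C3. The acetal keeps O4 from acting as a leaving group during this step.

**16 back to 14 (key disconnection, C1–C5).** Cutting the α-ketol bond gives keto aldehyde 14, with aldehyde C1 and ketone C5. Forward, carbene catalysis makes C1 an acyl anion equivalent that adds to C5. This forms the ring, the quaternary carbinol and the C1 ketone in one redox-neutral step.

A version of 14 with two separate ethers on O4 and O1' was weighed and dropped. In it, polar Felkin–Anh control from C1' and the preference of the bulky side chain to lie trans to the C4 ether both favour the C5 epimer. No catalyst could be relied on to override two substrate biases.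

Tying O4 and O1' into one acetal makes 14 a cis-4,6-disubstituted 1,3-dioxan-5-one. A five-membered ring annulated onto a six-ring ketone from a tether on its α-carbon closes cis. In the cis-fused bicycle the C5 hydroxyl is necessarily trans to O4. The syn O4/O1' relation is exactly the cis, diequatorial (thermodynamically preferred) dioxanone.

**14 back to 13, 12 and 11.** Both carbonyls of 14 are introduced in one double oxidation of diol 13, so the sensitive keto aldehyde exists for one step only. Diol 13 comes from hydrogenolysis of the two benzyl ethers of 12. Acetal 12 comes from the syn-1,3-diol 11, in which only O4 and O1' are free and the acetal can form in one way only.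

**11 back to 10 (C4 stereocentre).** The syn-1,3-diol is the product of a chelation-controlled reduction of β-hydroxy ketone 10. C4 is thus set from C1' through a six-membered boron chelate. The C5 benzyloxy group is a placeholder for the later ketone; its configuration is lost in 14.

**10 back to 7 and 9, and 7 back to 6 (C4–C3).** The ketone is cut at C4–C3 into Weinreb amide 7 and Grignard reagent 9, made from bromide 8. Reagent 9 brings C1–C3 with C1 as a benzyl ether. Amide 7 comes from imide 6 with return of auxiliary 1.

**6 back to 3 and 4, and 3 back to 1 and 2 (C5–C1').** The C5–C1' bond is an auxiliary-controlled syn-glycolate aldol between imide 3 and aldehyde 4. It sets C1' absolutely. Imide 3 is the acylation product of 1 and 2.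

## Alternatives that were turned down

**Alternative 1: ring-closing metathesis at C2=C3.**
- Disconnection and key step: diene A2 has a vinyl ketone and a vinyl carbinol acetate on the acetal-protected C5. The second-generation Grubbs catalyst (H2IMes)(PCy3)Cl2Ru=CHPh would close it to A1 with loss of ethylene.
- For it: no stereocentre is made in the ring closure, and the enone arrives without a dehydrogenation. A1 is identical with 20, one deprotection from 21. On the endgame this route is stronger than the chosen one, which needs steps 10 to 12 to reach the same compound.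
- Against it: all the difficulty moves into A2. The quaternary C5 must be built in an open chain between two oxygenated stereocentres, for example by addition to a ketone flanked by two α-alkoxy centres. That is the facial problem that made the acyclic benzoin substrate unattractive. A2 also contains a polymerizable vinyl ketone on a neopentyl carbon, a slow partner in metathesis.
- Comparison: the chosen route creates C5 during ring closure under ring-fusion control and pays for it with a longer endgame.

**Alternative 2: Achmatowicz pyranone to cyclopentenone.**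
- Disconnection and key step: C4–C5. Et3N opens pyranone A4 to an oxo-enal, and the enediolate carbon C5 adds to the aldehyde carbon to give A3.
- For it: this is clearly the shortest route (furan chemistry, oxidation, rearrangement). The enone and both ring oxygens arrive together. With O1' silylated, acylating the secondary O4 in the presence of the tertiary O5 is trivial. On step count and on hydroxyl differentiation it beats the chosen strategy.
- Against it: C4 and C5 are both formed in a reversible, base-mediated aldol through a planar enediolate. The C4/C5 relation is left to thermodynamics, and the C5/C1' relation to acyclic 1,2-induction from one silyloxy centre. Up to four diastereomers are possible. The product is exposed to the base that also promotes retro-aldol and epimerization.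
- Comparison: the chosen route is longer, but each stereocentre is set by one identifiable control element (auxiliary, chelate, ring fusion).

**Alternative 3: rhodium alkynal hydroacylation at C1–C2.**
- Disconnection and key step: [Rh(dppe)]2(BF4)2 would add the aldehyde C–H bond of alkynal A6 across its terminal alkyne in trans fashion to give A5.
- For it: it is atom-economic and redox-neutral, the enone forms directly, and no stereocentre is made. O4 is already differentiated as a silyl ether, so the later acylation needs no acetal migration. On that point it is as strong as the chosen route.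
- Against it: A6 is an aldehyde on a fully substituted, doubly oxygenated carbon. Acyl rhodium hydrides from such hindered aldehydes tend to lose CO, which stops turnover. The cyclization is established mainly for internal alkynes, whereas A6 must carry a terminal one with a propargylic silyl ether. As in alternative 1, the quaternary C5 must be assembled acyclically.
- Comparison: the chosen benzoin step uses an unhindered aldehyde as donor and a strongly activated ketone as acceptor, and it builds C5 itself.

Key step: step 9

## Route

Remark: pentadecanal (4), (benzyloxy)acetyl chloride (2) and benzyl 3-bromopropyl ether (8) are taken as commercial. The O4/O1' pair is carried as one isopropylidene acetal through the key step for the reasons given above.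

Step 1
Reactants: 1 (4R)-4-benzyl-1,3-oxazolidin-2-one; 2 (benzyloxy)acetyl chloride
Product: 3 (4R)-4-benzyl-3-[(benzyloxy)acetyl]-1,3-oxazolidin-2-one
Conditions: n-BuLi, THF, −78 °C; then 2, −78 to 0 °C
Reagents that add atoms: none
Why: N-acylation of the lithiated oxazolidinone by the acid chloride, a standard imide formation. The glycolate α-carbon becomes C5 and its carbonyl carbon becomes C4; no stereocentre is affected.

Step 2
Reactants: 3 (4R)-4-benzyl-3-[(benzyloxy)acetyl]-1,3-oxazolidin-2-one; 4 pentadecanal
Product: 6 (4R)-4-benzyl-3-[(2R,3S)-2-(benzyloxy)-3-hydroxyheptadecanoyl]-1,3-oxazolidin-2-one, via dibutylboron Z-enolate 5 (not isolated)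
Conditions: Bu2BOTf, Et3N, CH2Cl2, −78 to 0 °C; 4, −78 to 0 °C; then H2O2, MeOH, pH 7 buffer, 0 °C
Reagents that add atoms: none
Why: Evans syn-glycolate aldol through the Z-boron enolate in a closed chair transition state. The (R)-benzyl auxiliary blocks one enolate face, so the new C5–C1' bond is formed with C1' as S and the C5 ether syn to it.

Step 3
Reactants: 6 (4R)-4-benzyl-3-[(2R,3S)-2-(benzyloxy)-3-hydroxyheptadecanoyl]-1,3-oxazolidin-2-one
Product: 7 (2R,3S)-2-(benzyloxy)-3-hydroxy-N-methoxy-N-methylheptadecanamide
Conditions: MeNH(OMe)·HCl, AlMe3, CH2Cl2, −20 to 0 °C; aq. potassium sodium tartrate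
Reagents that add atoms: N,O-dimethylhydroxylamine hydrochloride, CNOC.Cl
Why: Aluminium amide transamination of the imide to the Weinreb amide, assisted by the free β-hydroxyl. Auxiliary 1 is returned and neither stereocentre is touched.

Step 4
Reactants: 7 (2R,3S)-2-(benzyloxy)-3-hydroxy-N-methoxy-N-methylheptadecanamide; 8 benzyl 3-bromopropyl ether
Product: 10 (5R,6S)-1,5-bis(benzyloxy)-6-hydroxyicosan-4-one, via [3-(benzyloxy)propyl]magnesium bromide 9 (not isolated)
Conditions: 8, Mg, THF, rt; then 7, THF, −20 to 0 °C (3 equiv of 9); aq. NH4Cl
Reagents that add atoms: none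
Why: Grignard addition to a Weinreb amide stops at the ketone because the chelated tetrahedral adduct survives until the quench. One equivalent of 9 is spent on the free hydroxyl. The step forms C4–C3 and brings C1 as a benzyl ether.

Step 5
Reactants: 10 (5R,6S)-1,5-bis(benzyloxy)-6-hydroxyicosan-4-one
Product: 11 (4R,5R,6S)-1,5-bis(benzyloxy)icosane-4,6-diol
Conditions: Et2BOMe, THF–MeOH (4:1), −78 °C; NaBH4, −78 °C; then H2O2, aq. NaOH, 0 °C
Reagents that add atoms: none
Why: Narasaka–Prasad reduction. Boron ties the hydroxyl and the ketone into a six-membered chelate, and hydride adds axially to give the 1,3-syn diol, which makes C4 R. The axial C5 benzyloxy group lies anti to the incoming hydride, so the polar α-effect and the chelate agree.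

Step 6
Reactants: 11 (4R,5R,6S)-1,5-bis(benzyloxy)icosane-4,6-diol
Product: 12 (4R,5R,6S)-5-(benzyloxy)-4-[3-(benzyloxy)propyl]-2,2-dimethyl-6-tetradecyl-1,3-dioxane
Conditions: Me2C(OMe)2, PPTS (cat.), CH2Cl2, rt
Reagents that add atoms: 2,2-dimethoxypropane, COC(C)(C)OC
Why: Acid-catalysed acetalization of the only two free hydroxyls. A syn-1,3-diol closes readily to the chair dioxane with both carbon substituents equatorial.

Step 7
Reactants: 12 (4R,5R,6S)-5-(benzyloxy)-4-[3-(benzyloxy)propyl]-2,2-dimethyl-6-tetradecyl-1,3-dioxane
Product: 13 (4R,5R,6S)-4-(3-hydroxypropyl)-2,2-dimethyl-6-tetradecyl-1,3-dioxan-5-ol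
Conditions: H2 (1 atm), Pd(OH)2 on carbon, EtOAc, rt
Reagents that add atoms: none
Why: Hydrogenolysis of both benzyl ethers frees the ring carbinol and the primary alcohol. The acetal and the saturated chain are inert under these neutral conditions.

Step 8
Reactants: 13 (4R,5R,6S)-4-(3-hydroxypropyl)-2,2-dimethyl-6-tetradecyl-1,3-dioxan-5-ol
Product: 14 3-[(4R,6S)-2,2-dimethyl-5-oxo-6-tetradecyl-1,3-dioxan-4-yl]propanal
Conditions: (COCl)2, DMSO, CH2Cl2, −78 °C; i-Pr2NEt, −78 to −20 °C
Reagents that add atoms: none
Why: Swern oxidation of both hydroxyls at once. Both are activated as alkoxysulfonium ions before the base is added, so no hydroxy aldehyde can close to a lactol and be over-oxidized. The hindered amine at low temperature leaves the two α-centres of the new dioxanone untouched.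

Step 9
Reactants: 14 3-[(4R,6S)-2,2-dimethyl-5-oxo-6-tetradecyl-1,3-dioxan-4-yl]propanal
Product: 16 (4S,4aS,7aR)-4a-hydroxy-2,2-dimethyl-4-tetradecylhexahydrocyclopenta[d][1,3]dioxin-5-one, via Breslow enaminol 15 (not isolated)
Conditions: 2-(pentafluorophenyl)-6,7-dihydro-5H-pyrrolo[2,1-c][1,2,4]triazol-2-ium tetrafluoroborate (15 mol %), Et3N (20 mol %), CH2Cl2 (0.02 M), rt
Reagents that add atoms: none
Why: The triazolylidene released by Et3N adds to the aldehyde carbon C1, and proton transfer gives the Breslow enaminol 15, an acyl anion equivalent. Its nucleophilic carbon C1 attacks the ketone carbon C5 in a 5-exo-trig closure while the enol proton passes to the developing alkoxide; loss of the carbene then unveils the C1 ketone and returns the catalyst. The closest known reaction type is the carbene-catalysed intramolecular crossed aldehyde–ketone benzoin of δ-keto aldehydes, including closures onto cyclic ketones from a tether on the α-carbon, which give cis-fused bicyclic tertiary ketols. The new stereocentre C5 is set by the substrate: the tether is equatorial on the chair of the cis-disubstituted dioxanone and reaches the carbonyl without strain only along the axial direction, so the five-membered ring is fused cis and the C5 hydroxyl ends up trans to the C4 oxygen. The addition is reversible and the cis-fused bicycle is also the more stable isomer, so kinetic and thermodynamic control agree and an achiral carbene is enough. The step needs the crossed intramolecular path to beat aldehyde self-condensation, which high dilution and the strong activation of the ketone by its two α-oxygens secure. It also needs C4 and C1' to keep their configuration, which the weak amine base and the fact that the cis-dioxanone is the preferred epimer secure. The saturated C2–C3 tether rules out homoenolate pathways, and 16 has a single enolizable position, C2.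

Step 10
Reactants: 16 (4S,4aS,7aR)-4a-hydroxy-2,2-dimethyl-4-tetradecylhexahydrocyclopenta[d][1,3]dioxin-5-one
Product: 18 (4S,4aS,7aR)-2,2-dimethyl-4-tetradecyl-4a-[(trimethylsilyl)oxy]-4a,7a-dihydro-4H-cyclopenta[d][1,3]dioxin-5-one, via bis(trimethylsilyl) enol ether 17 (not isolated)
Conditions: TMSOTf, Et3N, CH2Cl2, 0 °C; then Pd(OAc)2, MeCN, rt
Reagents that add atoms: trimethylsilyl trifluoromethanesulfonate, C[Si](C)(C)OS(=O)(=O)C(F)(F)F
Why: Soft enolization silylates the tertiary hydroxyl and gives the only possible enol silane, C1=C2, because C5 is quaternary. Saegusa–Ito oxidation with divalent palladium then forms the palladium enolate, and β-hydride elimination from C3 installs C2=C3. O4 is still an acetal oxygen and is no leaving group for the zerovalent palladium that forms.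

Step 11
Reactants: 18 (4S,4aS,7aR)-2,2-dimethyl-4-tetradecyl-4a-[(trimethylsilyl)oxy]-4a,7a-dihydro-4H-cyclopenta[d][1,3]dioxin-5-one
Product: 19 (4S,5R,9R)-9-hydroxy-2,2-dimethyl-4-tetradecyl-1,3-dioxaspiro[4.4]non-7-en-6-one
Conditions: CSA (20 mol %), acetone (1 equiv H2O), rt
Reagents that add atoms: none
Why: Acid cleaves the tertiary silyl ether and opens the six-membered acetal, which recloses onto O5 and O1'; this is a known acid-catalysed acetal migration. The five-membered dioxolane is favoured because the dioxane must carry an axial methyl and is fused to a nearly flat cyclopentenone; O4 and O5 are trans and cannot be bridged. Only the C4 hydroxyl is left free.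

Step 12
Reactants: 19 (4S,5R,9R)-9-hydroxy-2,2-dimethyl-4-tetradecyl-1,3-dioxaspiro[4.4]non-7-en-6-one
Product: 20 (4S,5S,9R)-2,2-dimethyl-6-oxo-4-tetradecyl-1,3-dioxaspiro[4.4]non-7-en-9-yl acetate
Conditions: Ac2O, pyridine, DMAP (cat.), CH2Cl2, 0 °C to rt
Reagents that add atoms: acetic anhydride, CC(=O)OC(C)=O
Why: DMAP-catalysed acylation of the only free hydroxyl. C5 is quaternary, so the new β-acyloxy ketone has no path for elimination through C5.

Step 13
Reactants: 20 (4S,5S,9R)-2,2-dimethyl-6-oxo-4-tetradecyl-1,3-dioxaspiro[4.4]non-7-en-9-yl acetate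
Product: 21 (1R,5S)-5-hydroxy-5-[(1S)-1-hydroxypentadecyl]-4-oxocyclopent-2-en-1-yl acetate
Conditions: TFA–H2O (9:1), CH2Cl2, 0 °C
Reagents that add atoms: none
Why: Acidic hydrolysis of the isopropylidene acetal frees O5 and O1'. The acetate and the enone tolerate cold aqueous trifluoroacetic acid, and acid avoids the base-induced acetyl migration, retro-aldol cleavage and elimination to which 21 is prone.

## Compound list

1 | (4R)-4-benzyl-1,3-oxazolidin-2-one | O=C1N[C@H](Cc2ccccc2)CO1 | starting material
2 | (benzyloxy)acetyl chloride | O=C(Cl)COCc1ccccc1 | starting material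
3 | (4R)-4-benzyl-3-[(benzyloxy)acetyl]-1,3-oxazolidin-2-one | O=C(COCc1ccccc1)N1[C@H](Cc2ccccc2)COC1=O | intermediate
4 | pentadecanal | CCCCCCCCCCCCCCC=O | starting material
5 | dibutylboron Z-enolate of 3, (4R)-4-benzyl-3-{(Z)-2-(benzyloxy)-1-[(dibutylboranyl)oxy]ethenyl}-1,3-oxazolidin-2-one | CCCCB(CCCC)O/C(=C\OCc1ccccc1)N1[C@H](Cc2ccccc2)COC1=O | intermediate
6 | (4R)-4-benzyl-3-[(2R,3S)-2-(benzyloxy)-3-hydroxyheptadecanoyl]-1,3-oxazolidin-2-one | CCCCCCCCCCCCCC[C@H](O)[C@@H](OCc1ccccc1)C(=O)N1[C@H](Cc2ccccc2)COC1=O | intermediate
7 | (2R,3S)-2-(benzyloxy)-3-hydroxy-N-methoxy-N-methylheptadecanamide | CCCCCCCCCCCCCC[C@H](O)[C@@H](OCc1ccccc1)C(=O)N(C)OC | intermediate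
8 | benzyl 3-bromopropyl ether | BrCCCOCc1ccccc1 | starting material
9 | [3-(benzyloxy)propyl]magnesium bromide | Br[Mg]CCCOCc1ccccc1 | intermediate
10 | (5R,6S)-1,5-bis(benzyloxy)-6-hydroxyicosan-4-one | CCCCCCCCCCCCCC[C@H](O)[C@@H](OCc1ccccc1)C(=O)CCCOCc1ccccc1 | intermediate
11 | (4R,5R,6S)-1,5-bis(benzyloxy)icosane-4,6-diol | CCCCCCCCCCCCCC[C@H](O)[C@@H](OCc1ccccc1)[C@H](O)CCCOCc1ccccc1 | intermediate
12 | (4R,5R,6S)-5-(benzyloxy)-4-[3-(benzyloxy)propyl]-2,2-dimethyl-6-tetradecyl-1,3-dioxane | CCCCCCCCCCCCCC[C@@H]1OC(C)(C)O[C@H](CCCOCc2ccccc2)[C@@H]1OCc1ccccc1 | intermediate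
13 | (4R,5R,6S)-4-(3-hydroxypropyl)-2,2-dimethyl-6-tetradecyl-1,3-dioxan-5-ol | CCCCCCCCCCCCCC[C@@H]1OC(C)(C)O[C@H](CCCO)[C@@H]1O | intermediate
14 | 3-[(4R,6S)-2,2-dimethyl-5-oxo-6-tetradecyl-1,3-dioxan-4-yl]propanal (key-step precursor) | CCCCCCCCCCCCCC[C@@H]1OC(C)(C)O[C@H](CCC=O)C1=O | intermediate
15 | Breslow enaminol of 14, 3-[(4R,6S)-2,2-dimethyl-5-oxo-6-tetradecyl-1,3-dioxan-4-yl]-1-[2-(pentafluorophenyl)-6,7-dihydro-5H-pyrrolo[2,1-c][1,2,4]triazol-3(2H)-ylidene]propan-1-ol (alkene geometry not defined) | CCCCCCCCCCCCCC[C@@H]1OC(C)(C)O[C@H](CCC(O)=C2N(c3c(F)c(F)c(F)c(F)c3F)N=C3CCCN23)C1=O | intermediate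
16 | (4S,4aS,7aR)-4a-hydroxy-2,2-dimethyl-4-tetradecylhexahydrocyclopenta[d][1,3]dioxin-5-one (cis-fused; 4a = C5, 7a = C4, 5 = C1 of 21; key-step product) | CCCCCCCCCCCCCC[C@@H]1OC(C)(C)O[C@@H]2CCC(=O)[C@]12O | intermediate
17 | bis(trimethylsilyl) derivative of 16: trimethylsilyl enol ether at C1=C2 and trimethylsilyl ether at O5, ring configuration as in 16 | CCCCCCCCCCCCCC[C@@H]1OC(C)(C)O[C@@H]2CC=C(O[Si](C)(C)C)[C@]12O[Si](C)(C)C | intermediate
18 | (4S,4aS,7aR)-2,2-dimethyl-4-tetradecyl-4a-[(trimethylsilyl)oxy]-4a,7a-dihydro-4H-cyclopenta[d][1,3]dioxin-5-one | CCCCCCCCCCCCCC[C@@H]1OC(C)(C)O[C@@H]2C=CC(=O)[C@]12O[Si](C)(C)C | intermediate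
19 | (4S,5R,9R)-9-hydroxy-2,2-dimethyl-4-tetradecyl-1,3-dioxaspiro[4.4]non-7-en-6-one | CCCCCCCCCCCCCC[C@@H]1OC(C)(C)O[C@@]12C(=O)C=C[C@H]2O | intermediate
20 | (4S,5S,9R)-2,2-dimethyl-6-oxo-4-tetradecyl-1,3-dioxaspiro[4.4]non-7-en-9-yl acetate | CCCCCCCCCCCCCC[C@@H]1OC(C)(C)O[C@@]12C(=O)C=C[C@H]2OC(C)=O | intermediate
21 | (1R,5S)-5-hydroxy-5-[(1S)-1-hydroxypentadecyl]-4-oxocyclopent-2-en-1-yl acetate | CCCCCCCCCCCCCC[C@H](O)[C@@]1(O)C(=O)C=C[C@H]1OC(C)=O | target

## Step count and least certain steps

Total step count: 13. Longest linear sequence: 13 steps (from 1 to 21).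

**Step 9 (key step).**
- What may go wrong: slow addition to a ketone that is branched on both α-carbons, which would let intermolecular aldehyde self-condensation or aldol chemistry take over. A second risk is base-mediated epimerization of the dioxanone α-centres (C4, C1') during a long reaction, which would erode the enantiomeric and diastereomeric purity.
- Fallback: it sets out from 14 and returns at 16. Reductive ketyl cyclization of 14 with SmI2 and t-BuOH in THF at −78 °C, a known aldehyde–ketone pinacol closure that gives cis-fused diols, should give the bicyclic diol F1. The aldehyde is reduced first, and the ring C–O bonds of the dioxanone lie near the carbonyl plane and are poorly placed for reductive cleavage. Oxidation of the secondary carbinol of F1 with SO3·pyridine, DMSO and i-Pr2NEt would then give 16.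

**Step 11.**
- What may go wrong: incomplete or unselective migration of the acetal, giving an equilibrium mixture of six- and five-membered isopropylidene isomers, or loss of the acetal altogether.
- Fallback: it sets out from 18 and returns at 21, bypassing 19 and 20. Aqueous acetic acid would strip the silyl ether and the acetal to the triol enone F2. Phenylboronic acid (toluene, MgSO4) should then mask the O5/O1' diol as the cyclic boronate F3. Acylation with Ac2O and pyridine would give F4, and neutral exchange of the boronate with pinacol would give 21. Which diol the boronic acid takes is itself not certain.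

**Step 10.**
- What may go wrong: opening or migration of the acetal by the silyl triflate during enol silane formation, and incomplete dehydrogenation in the palladium step.
- Fallback: it sets out from 16 and returns at 19. The dianion of 16 (LDA, 2.2 equiv, THF, −78 °C) would be selenylated with PhSeCl to the α-phenylselenyl ketone F5. Oxidation with H2O2 and pyridine and syn elimination of the selenoxide would give enone F6 with a free tertiary hydroxyl. F6 enters the conditions of step 11 directly and should give 19.

**Step 5.**
- What may go wrong: lower syn selectivity than expected if the C5 benzyloxy group competes for boron and loosens the chelate.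
- Fallback: it sets out from 10 and returns at 11, and replaces chelate control with reagent control. Silylation (TBSOTf, 2,6-lutidine) would give F7. Reduction with BH3·SMe2 and (S)-1-methyl-3,3-diphenyltetrahydro-1H,3H-pyrrolo[1,2-c][1,3,2]oxazaborole (20 mol %), with the branched C5 side as the large group, should give the (4R)-alcohol F8. Desilylation with Bu4NF would give 11.

## Further compounds

F1 | step 9 | cis-fused pinacol diol, 2,2-dimethyl-4-tetradecylhexahydrocyclopenta[d][1,3]dioxine-4a,5-diol, ring-fusion configuration as in 16, C1 carbinol configuration not defined | CCCCCCCCCCCCCC[C@@H]1OC(C)(C)O[C@@H]2CCC(O)[C@]12O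
F2 | step 11 | (4R,5S)-4,5-dihydroxy-5-[(1S)-1-hydroxypentadecyl]cyclopent-2-en-1-one | CCCCCCCCCCCCCC[C@H](O)[C@@]1(O)C(=O)C=C[C@H]1O
F3 | step 11 | cyclic phenylboronate of F2 on O5 and O1', 9-hydroxy-2-phenyl-4-tetradecyl-1,3-dioxa-2-boraspiro[4.4]non-7-en-6-one, configuration as in 19 | CCCCCCCCCCCCCC[C@@H]1OB(c3ccccc3)O[C@@]12C(=O)C=C[C@H]2O
F4 | step 11 | O4-acetate of F3, configuration as in 20 | CCCCCCCCCCCCCC[C@@H]1OB(c3ccccc3)O[C@@]12C(=O)C=C[C@H]2OC(C)=O
F5 | step 10 | C2-phenylselenyl derivative of 16, configuration at C2 not defined | CCCCCCCCCCCCCC[C@@H]1OC(C)(C)O[C@@H]2CC([Se]c3ccccc3)C(=O)[C@]12O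
F6 | step 10 | (4S,4aS,7aR)-4a-hydroxy-2,2-dimethyl-4-tetradecyl-4a,7a-dihydro-4H-cyclopenta[d][1,3]dioxin-5-one | CCCCCCCCCCCCCC[C@@H]1OC(C)(C)O[C@@H]2C=CC(=O)[C@]12O
F7 | step 5 | (5R,6S)-1,5-bis(benzyloxy)-6-[(tert-butyldimethylsilyl)oxy]icosan-4-one | CCCCCCCCCCCCCC[C@H](O[Si](C)(C)C(C)(C)C)[C@@H](OCc1ccccc1)C(=O)CCCOCc1ccccc1
F8 | step 5 | (4R,5S,6S)-1,5-bis(benzyloxy)-6-[(tert-butyldimethylsilyl)oxy]icosan-4-ol | CCCCCCCCCCCCCC[C@H](O[Si](C)(C)C(C)(C)C)[C@@H](OCc1ccccc1)[C@H](O)CCCOCc1ccccc1
A1 | alternative 1 | (4S,5S,9R)-2,2-dimethyl-6-oxo-4-tetradecyl-1,3-dioxaspiro[4.4]non-7-en-9-yl acetate, identical with 20 | CCCCCCCCCCCCCC[C@@H]1OC(C)(C)O[C@@]12C(=O)C=C[C@H]2OC(C)=O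
A2 | alternative 1 | metathesis substrate, 1-[2,2-dimethyl-4-(prop-2-enoyl)-5-tetradecyl-1,3-dioxolan-4-yl]prop-2-en-1-yl acetate, configuration as in 21 | CCCCCCCCCCCCCC[C@@H]1OC(C)(C)O[C@]1(C(=O)C=C)[C@@H](C=C)OC(C)=O
A3 | alternative 2 | (4R,5R)-5-[(1S)-1-{[tert-butyl(dimethyl)silyl]oxy}pentadecyl]-4,5-dihydroxycyclopent-2-en-1-one | CCCCCCCCCCCCCC[C@H](O[Si](C)(C)C(C)(C)C)[C@@]1(O)C(=O)C=C[C@H]1O
A4 | alternative 2 | Achmatowicz pyranone, 2-[(1S)-1-{[tert-butyl(dimethyl)silyl]oxy}pentadecyl]-6-hydroxy-2H-pyran-3(6H)-one, ring centres not defined | CCCCCCCCCCCCCC[C@H](O[Si](C)(C)C(C)(C)C)C1OC(O)C=CC1=O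
A5 | alternative 3 | (4S,5S,9R)-9-{[tert-butyl(dimethyl)silyl]oxy}-2,2-dimethyl-4-tetradecyl-1,3-dioxaspiro[4.4]non-7-en-6-one | CCCCCCCCCCCCCC[C@@H]1OC(C)(C)O[C@@]12C(=O)C=C[C@H]2O[Si](C)(C)C(C)(C)C
A6 | alternative 3 | alkynal substrate, 4-(1-{[tert-butyl(dimethyl)silyl]oxy}prop-2-yn-1-yl)-2,2-dimethyl-5-tetradecyl-1,3-dioxolane-4-carbaldehyde, configuration as in 21 | CCCCCCCCCCCCCC[C@@H]1OC(C)(C)O[C@]1(C=O)[C@@H](C#C)O[Si](C)(C)C(C)(C)C
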